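The diarylheptanoid is cut at the bond between the ipso carbon of ring A (the 3-methoxy-4,5-dihydroxyphenyl ring) and C1. The C3 carbonyl sits two methylenes (C1, C2) away from that ipso carbon. The segment ring A–C1–C2–C3(=O) is therefore an opened 1-alkylcyclopropanol in which C3 is the carbinol carbon. A palladium-catalysed ring-opening arylation forges the aryl–C1 bond, breaks the strained C1–C3 bond and unmasks the ketone in a single operation, uniting both halves. Its precursors are a benzyl-protected ring A bromide and a symmetric cyclopropanol that carries the C4–C7 chain and benzyl-protected ring B. Hydrogenolysis finishes the synthesis.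

Key step: step 6

Remark on the chemistry: the chain is numbered C1 to C7 from ring A (3-methoxy-4,5-dioxygenated) to ring B (3,4-dioxygenated). The target and every compound of the main route are achiral. 9-BBN is drawn as its monomer.

Step 1
Reactants: 1 5-bromo-2-hydroxy-3-methoxybenzaldehyde (5-bromo-ortho-vanillin)
Product: 3 5-bromo-3-methoxybenzene-1,2-diol, via aryl formate 2 (not isolated)
Conditions: 30% aq. H2O2 (1.2 equiv), NaOH (1.1 equiv), THF/H2O, 0 °C to rt, N2; then 1 M HCl
Reagents that add atoms: hydrogen peroxide, OO
Why: Dakin oxidation, in which hydroperoxide adds to the aldehyde of the ortho-hydroxybenzaldehyde, the electron-rich aryl group migrates to oxygen and the formate is saponified in the same alkaline medium, while the aryl bromide and the methyl ether are inert to cold alkaline peroxide.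

Step 2
Reactants: 3 5-bromo-3-methoxybenzene-1,2-diol
Product: 4 1,2-bis(benzyloxy)-5-bromo-3-methoxybenzene (ring A fragment)
Conditions: BnBr (2.4 equiv), K2CO3 (3 equiv), degassed DMF, rt to 60 °C, N2
Reagents that add atoms: benzyl bromide, BrCc1ccccc1
Why: Williamson ether synthesis, in which both phenoxides, including the flanked central one, are alkylated by the reactive benzylic bromide in a dipolar aprotic solvent, and exclusion of oxygen protects the freshly prepared catechol from quinone formation until it is capped.

Step 3
Reactants: 5 4-bromobenzene-1,2-diol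
Product: 6 1,2-bis(benzyloxy)-4-bromobenzene (ring B fragment)
Conditions: BnBr (2.4 equiv), K2CO3 (3 equiv), degassed DMF, rt to 60 °C, N2
Reagents that add atoms: benzyl bromide, BrCc1ccccc1
Why: The same Williamson double O-benzylation applies to an unhindered catechol, and the aryl bromide does not react with carbonate or with benzyl bromide.

Step 4
Reactants: 6 1,2-bis(benzyloxy)-4-bromobenzene; 7 methyl pent-4-enoate; 8 9-borabicyclo[3.3.1]nonane (9-BBN)
Product: 10 methyl 5-[3,4-bis(benzyloxy)phenyl]pentanoate, via B-alkyl borane 9 (not isolated)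
Conditions: 7 (1.3 equiv), 8 (0.5 M in THF, 1.35 equiv), THF, 0 °C to rt; then 6 (1.0 equiv), Pd(dppf)Cl2 (4 mol %), aq. K3PO4 (3 equiv), DMF, 60 °C, one pot
Reagents that add atoms: none
Why: Anti-Markovnikov hydroboration of the terminal alkene by 9-BBN, which leaves the ester alone at room temperature, is followed by a B-alkyl Suzuki–Miyaura coupling in which the wide-bite-angle dppf ligand favours reductive elimination over beta-hydride elimination and the phosphate base spares the methyl ester from saponification.

Step 5
Reactants: 10 methyl 5-[3,4-bis(benzyloxy)phenyl]pentanoate; 11 ethylmagnesium bromide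
Product: 12 1-{4-[3,4-bis(benzyloxy)phenyl]butyl}cyclopropan-1-ol
Conditions: Ti(OiPr)4 (0.3 equiv), 11 (2.8 equiv, slow addition), THF, 0 °C to rt; cold sat. aq. NH4Cl quench
Reagents that add atoms: none
Why: Kulinkovich cyclopropanation, in which two ethyl groups on titanium collapse with loss of ethane to a titanacyclopropane that acts as a 1,2-dicarbanion on the ester carbonyl and so installs C1 and C2, the benzyl aryl ethers being inert and the carbinol carbon non-stereogenic because its two ring methylenes are identical.

Step 6
Reactants: 4 1,2-bis(benzyloxy)-5-bromo-3-methoxybenzene; 12 1-{4-[3,4-bis(benzyloxy)phenyl]butyl}cyclopropan-1-ol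
Product: 13 1-[3,4-bis(benzyloxy)-5-methoxyphenyl]-7-[3,4-bis(benzyloxy)phenyl]heptan-3-one
Conditions: 4 (1.2 equiv), 12 (1.0 equiv), Pd(OAc)2 (5 mol %), XPhos (10 mol %), Cs2CO3 (2 equiv), degassed toluene, 80 °C, Ar
Reagents that add atoms: none
Why: Zerovalent palladium formed from Pd(OAc)2 and XPhos inserts into the C–Br bond of 4, whose two ortho positions carry only hydrogen; carbonate-assisted exchange of bromide for the cyclopropanolate of 12 gives an aryl alkoxide of divalent palladium, strain-driven beta-carbon elimination cleaves the C1–C3 bond to a beta-keto alkyl palladium homoenolate, and reductive elimination makes the ipso carbon–C1 bond. The closest known reaction type is exactly this one, the palladium-catalysed ring-opening cross-coupling of 1-alkylcyclopropanols with aryl bromides. No ring is closed and no stereocentre is created, the only ring event being the opening of the three-membered ring. The selectivity needed is reductive elimination ahead of beta-hydride elimination from C2 of the homoenolate, which the bulky, electron-rich dialkylbiaryl phosphine should secure by accelerating C–C bond formation and blocking the free coordination site that a hydride shift requires. The site of ring cleavage raises no question because the two ring methylenes of 12 are equivalent, so the carbonyl can only appear at C3. The benzyl and methyl ethers are spectators, and the slight excess of 4 lets any vinyl ketone that does form be captured by Heck arylation as the aryl enone, which step 7 would reduce to the same target, whereas vinyl ketone left unarylated does not converge and must be removed by chromatography.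

Step 7
Reactants: 13 1-[3,4-bis(benzyloxy)-5-methoxyphenyl]-7-[3,4-bis(benzyloxy)phenyl]heptan-3-one
Product: 14 1-(3,4-dihydroxy-5-methoxyphenyl)-7-(3,4-dihydroxyphenyl)heptan-3-one (CNP0126174.0)
Conditions: H2 (1 atm), 10% Pd/C, EtOAc/EtOH, rt; filtration through Celite under Ar
Reagents that add atoms: none
Why: Catalytic hydrogenolysis cleaves all four benzylic C–O bonds under neutral conditions and leaves the aryl methyl ether and the non-benzylic dialkyl ketone untouched, while oxygen-free handling protects the two liberated catechol units.

Compound list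
1 | 5-bromo-2-hydroxy-3-methoxybenzaldehyde | COc1cc(Br)cc(C=O)c1O | starting material
2 | 5-bromo-2-hydroxy-3-methoxyphenyl formate | COc1cc(Br)cc(OC=O)c1O | intermediate
3 | 5-bromo-3-methoxybenzene-1,2-diol | COc1cc(Br)cc(O)c1O | intermediate
4 | 1,2-bis(benzyloxy)-5-bromo-3-methoxybenzene | COc1cc(Br)cc(OCc2ccccc2)c1OCc1ccccc1 | intermediate
5 | 4-bromobenzene-1,2-diol | Oc1ccc(Br)cc1O | starting material
6 | 1,2-bis(benzyloxy)-4-bromobenzene | Brc1ccc(OCc2ccccc2)c(OCc2ccccc2)c1 | intermediate
7 | methyl pent-4-enoate | C=CCCC(=O)OC | starting material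
8 | 9-borabicyclo[3.3.1]nonane (9-BBN) | B1C2CCCC1CCC2 | starting material
9 | methyl 5-(9-borabicyclo[3.3.1]nonan-9-yl)pentanoate | COC(=O)CCCCB1C2CCCC1CCC2 | intermediate
10 | methyl 5-[3,4-bis(benzyloxy)phenyl]pentanoate | COC(=O)CCCCc1ccc(OCc2ccccc2)c(OCc2ccccc2)c1 | intermediate
11 | ethylmagnesium bromide | CC[Mg]Br | starting material
12 | 1-{4-[3,4-bis(benzyloxy)phenyl]butyl}cyclopropan-1-ol | OC1(CCCCc2ccc(OCc3ccccc3)c(OCc3ccccc3)c2)CC1 | intermediate
13 | 1-[3,4-bis(benzyloxy)-5-methoxyphenyl]-7-[3,4-bis(benzyloxy)phenyl]heptan-3-one | COc1cc(CCC(=O)CCCCc2ccc(OCc3ccccc3)c(OCc3ccccc3)c2)cc(OCc2ccccc2)c1OCc1ccccc1 | intermediate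
14 | 1-(3,4-dihydroxy-5-methoxyphenyl)-7-(3,4-dihydroxyphenyl)heptan-3-one | COc1cc(CCC(=O)CCCCc2ccc(O)c(O)c2)cc(O)c1O | target

Total step count: 7.
Longest linear sequence: 5 steps (steps 3, 4, 5, 6 and 7, from 5 to 14). The ring A branch (steps 1 and 2) joins at step 6.

Steps most likely to fail

Step 6. Beta-hydride elimination from the palladium homoenolate may overtake reductive elimination. Base-induced isomerisation of the cyclopropanol to an unarylated open-chain ketone may also drain the nucleophile. The fallback sets out from 12 and separates ring opening from arylation.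
- Aerobic dehydrogenative ring opening (Pd(OAc)2, pyridine, O2, toluene, 80 °C) deliberately drives the hydride elimination to the vinyl ketone 7-[3,4-bis(benzyloxy)phenyl]hept-1-en-3-one F1.
- A Mizoroki–Heck reaction of F1 with bromide 4 (Pd(OAc)2, P(o-tol)3, NaOAc, DMF, 100 °C) arylates the terminal alkene carbon to give (E)-1-[3,4-bis(benzyloxy)-5-methoxyphenyl]-7-[3,4-bis(benzyloxy)phenyl]hept-1-en-3-one F2.
- Under the conditions of step 7, F2 should lose its alkene and all four benzyl groups together, so the route is rejoined at 14.

Step 5. Direct addition of the Grignard reagent to the ester may compete with the titanium-mediated pathway. The strained alcohol may also open during quench or chromatography. The fallback sets out from 10 and builds the ring by carbenoid addition to an enol ether.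
- Aminolysis with MeNH(OMe)·HCl and iPrMgCl (THF, −20 °C) gives the Weinreb amide 5-[3,4-bis(benzyloxy)phenyl]-N-methoxy-N-methylpentanamide F3.
- MeMgBr (THF, 0 °C) converts it into 6-[3,4-bis(benzyloxy)phenyl]hexan-2-one F4.
- Kinetic deprotonation at the methyl group (LDA, THF, −78 °C, then TMSCl) gives ({6-[3,4-bis(benzyloxy)phenyl]hex-1-en-2-yl}oxy)trimethylsilane F5.
- Furukawa-modified Simmons–Smith cyclopropanation (Et2Zn, CH2I2, CH2Cl2, 0 °C) gives (1-{4-[3,4-bis(benzyloxy)phenyl]butyl}cyclopropoxy)trimethylsilane F6.
- Mild methanolysis (K2CO3, MeOH, 0 °C) returns to the route at 12.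

Step 4. Slow, base-dependent transmetalation from boron may allow protodeboronation of the alkyl borane and saponification of the ester in the aqueous medium. The fallback sets out from 6 and takes the alkyl nucleophile from a different precursor under base-free, anhydrous conditions.
- Zinc insertion into commercial methyl 5-bromopentanoate (Zn dust, LiCl, THF) gives (5-methoxy-5-oxopentyl)zinc bromide F7.
- Negishi coupling of F7 with 6 (Pd(OAc)2, SPhos, THF, rt to 50 °C) comes back to the route at 10.

Further compounds
F1 | step 6 | 7-[3,4-bis(benzyloxy)phenyl]hept-1-en-3-one | C=CC(=O)CCCCc1ccc(OCc2ccccc2)c(OCc2ccccc2)c1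
F2 | step 6 | (E)-1-[3,4-bis(benzyloxy)-5-methoxyphenyl]-7-[3,4-bis(benzyloxy)phenyl]hept-1-en-3-one | COc1cc(/C=C/C(=O)CCCCc2ccc(OCc3ccccc3)c(OCc3ccccc3)c2)cc(OCc2ccccc2)c1OCc1ccccc1
F3 | step 5 | 5-[3,4-bis(benzyloxy)phenyl]-N-methoxy-N-methylpentanamide | CON(C)C(=O)CCCCc1ccc(OCc2ccccc2)c(OCc2ccccc2)c1
F4 | step 5 | 6-[3,4-bis(benzyloxy)phenyl]hexan-2-one | CC(=O)CCCCc1ccc(OCc2ccccc2)c(OCc2ccccc2)c1
F5 | step 5 | ({6-[3,4-bis(benzyloxy)phenyl]hex-1-en-2-yl}oxy)trimethylsilane | C=C(CCCCc1ccc(OCc2ccccc2)c(OCc2ccccc2)c1)O[Si](C)(C)C
F6 | step 5 | (1-{4-[3,4-bis(benzyloxy)phenyl]butyl}cyclopropoxy)trimethylsilane | C[Si](C)(C)OC1(CCCCc2ccc(OCc3ccccc3)c(OCc3ccccc3)c2)CC1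
F7 | step 4 | (5-methoxy-5-oxopentyl)zinc bromide | COC(=O)CCCC[Zn]Br
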